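The route rests on cutting the C1–C10 bond of the seven-membered ring. The methyl-bearing quaternary C1 and the acyloxy carbon C6 both sit on the ring-fusion carbon C5, so C6–C5–C1 is a latent allyl unit common to both rings. A [3,3] shift of the allyl vinyl ether C10=C9–O–C6–C5=C1 in 10 trades the easily set C6–O stereocentre for the C1–C10 bond. One operation turns the five-membered ether into the cycloheptenone, fixes C1, and leaves a C9 ketone and a C5=C6 alkene as handles. The precursor is a lactone-derived 2-methylenetetrahydrofuran whose C6 carries a 2-methylcyclopentenyl group with C4 masked as a dioxolane.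

Key step: step 5

Numbering and faces: C1 is the methyl-bearing fusion carbon, followed by C2 and C3. C4 is the isopropyl carbinol, C5 the fusion CH, C6 the ester CH, then C7. C8 is the spiro-epoxide carbon (C14 is its CH2). C9 and C10 are the diol carbons, with C10 bonded to C1. β is the face of the C1 methyl and α the opposite face. The target is 1β-CH3, 4β-OH, 5α-H, 6α-O-acyl, 8α-O, 9α-OH, 10α-OH, which is (1S,4R,5S,6S,8S,9S,10S) in this numbering.

Assumption: the C9 carbinols 12–16, 18, 20, 21 and 26 are drawn as the 9β epimer expected from α-face hydride attack. The other epimer would simply be carried along, because C9 is flattened again in steps 13 and 17.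

Step 1
Reactants: 1 2-bromo-3-methylcyclopent-2-en-1-one; 2 ethylene glycol
Product: 3 6-bromo-7-methyl-1,4-dioxaspiro[4.4]non-6-ene
Conditions: p-TsOH (cat.), benzene, reflux, azeotropic removal of water
Reagents that add atoms: ethylene glycol (2), OCCO
Why: Acid-catalysed ketalisation; the α-bromine should keep the double bond in place (no deconjugation), as is usual for 2-bromoenone ketals.

Step 2
Reactants: 3 6-bromo-7-methyl-1,4-dioxaspiro[4.4]non-6-ene; 4 methyl 4-chloro-4-oxobutanoate
Product: 7 methyl 4-(7-methyl-1,4-dioxaspiro[4.4]non-6-en-6-yl)-4-oxobutanoate, via vinyllithium 5 (not isolated), via vinylzinc chloride 6 (not isolated)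
Conditions: n-BuLi, THF, −78 °C; ZnCl2, −78 to 0 °C; 4, Pd(PPh3)4 (3 mol %), 0 °C to rt
Reagents that add atoms: methyl 4-chloro-4-oxobutanoate (4), COC(=O)CCC(=O)Cl
Why: Bromine–lithium exchange gives a vinyl anion that cannot β-eliminate inside the five-membered ring, and after transmetalation to zinc the Negishi acylation should stop at the ketone and leave the methyl ester untouched.

Step 3
Reactants: 7 methyl 4-(7-methyl-1,4-dioxaspiro[4.4]non-6-en-6-yl)-4-oxobutanoate
Product: 9 (5S)-5-(7-methyl-1,4-dioxaspiro[4.4]non-6-en-6-yl)oxolan-2-one, via (4S)-hydroxy ester 8 (not isolated)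
Conditions: (R)-Me-CBS (15 mol %), BH3·SMe2, THF, −30 °C; MeOH; then DBU (10 mol %), toluene, 50 °C
Reagents that add atoms: none
Why: Corey–Bakshi–Shibata reduction followed by base-catalysed 5-exo-trig lactonisation: the fully substituted cyclopentenyl group acts as the large and the CH2 chain as the small ketone substituent, so the (R)-catalyst should give (S)-C6, and the acid-free ring closure avoids ionisation of the allylic carbinol.

Step 4
Reactants: 9 (5S)-5-(7-methyl-1,4-dioxaspiro[4.4]non-6-en-6-yl)oxolan-2-one
Product: 10 (2S)-2-(7-methyl-1,4-dioxaspiro[4.4]non-6-en-6-yl)-5-methylideneoxolane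
Conditions: Cp2TiMe2, toluene, 75 °C, dark; filtration through basic Al2O3
Reagents that add atoms: dimethyltitanocene, C[Ti](C)(C1C=CC=C1)C1C=CC=C1
Why: Petasis methylenation of the lactone carbonyl, a neutral carbonyl olefination that tolerates the ketal (which is needed here because a free C4 carbonyl would be methylenated first), leaves C6 untouched and gives the exocyclic enol ether, which is handled on basic media only.

Step 5
Reactants: 10 (2S)-2-(7-methyl-1,4-dioxaspiro[4.4]non-6-en-6-yl)-5-methylideneoxolane
Product: 11 (1R)-hydroazulenone (1β-CH3; C9 ketone; C5=C6 alkene; C4 dioxolane)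
Conditions: mesitylene (0.02 M), i-Pr2NEt (20 mol %), BHT (1 mol %), silylated sealed tube, 190 °C
Reagents that add atoms: none
Why: Heat drives a concerted, suprafacial [3,3] sigmatropic (Claisen) shift of the array C10=C9–O–C6–C5=C1, in which C6–O breaks while C1–C10 forms and C9 becomes a ketone. The closest known reaction type is the Claisen ring expansion of 2-methylene-5-vinyltetrahydrofurans to cyclohept-4-enones. The seven-membered carbocycle (C1, C5, C6, C7, C8, C9, C10) is closed by ring expansion of the five-membered ether: because C7–C8 ties C9 to C6, only a boat-like array is possible and only the cis C5=C6 ring alkene can result. The new quaternary centre C1 is controlled by C6, since C10 has to bond to the face of C1 on which the oxygen leaves C6, so (S)-C6 is translated into (R)-C1 (1β-methyl). The rearrangement must outrun acid-catalysed migration of the exocyclic double bond into the ether ring and heterolysis of the allylic C6–O bond; the amine buffer, the silylated glass and the electron-withdrawing C4 ketal next to the allyl unit should secure this. The price is a contact between C7 and the C1 methyl inside the fold, which is why a higher temperature than for unsubstituted cases is planned.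

Step 6
Reactants: 11 (1R)-hydroazulenone
Product: 12 9β-alcohol (1β-CH3; C5=C6; C4 dioxolane)
Conditions: NaBH4, MeOH, 0 °C
Reagents that add atoms: none
Why: Borohydride reduction that merely parks C9 as a carbinol so that borane can be used later; hydride should enter from the α face because the pseudo-axial C1 methyl covers the β face of C9, but the new centre is of no consequence since it is erased in step 13.

Step 7
Reactants: 12 9β-alcohol
Product: 13 9β-TBS ether (1β-CH3; C5=C6; C4 dioxolane)
Conditions: TBSCl, imidazole, DMF, rt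
Reagents that add atoms: tert-butyldimethylsilyl chloride, CC(C)(C)[Si](C)(C)Cl
Why: Standard silylation of a secondary alcohol; the TBS ether withstands borane, alkaline peroxide, PPTS and organocerium reagents and can later be removed without touching the ester.

Step 8
Reactants: 13 9β-TBS ether
Product: 15 trans-fused ketal alcohol (1β-CH3; 5α-H; 6α-OH; 9β-OTBS; C4 dioxolane), via 6α-alkylborane 14 (not isolated)
Conditions: BH3·THF, THF, 0 °C to rt; then NaOH, H2O2, 0 °C
Reagents that add atoms: hydrogen peroxide, OO
Why: Hydroboration–oxidation (syn, anti-Markovnikov): boron goes to the less substituted C6 and hydrogen to C5 on the face opposite to the angular methyl, as in the 5-ene steroids, so 5α-H (trans fusion) and, after C–B oxidation with retention, 6α-OH are set together.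

Step 9
Reactants: 15 trans-fused ketal alcohol
Product: 16 β-hydroxy ketone (C4 ketone; 5α-H; 6α-OH; 9β-OTBS)
Conditions: PPTS, acetone–H2O, 50 °C
Reagents that add atoms: water, O
Why: Mild acid-catalysed ketal hydrolysis; PPTS should be too weak to cleave the TBS ether, to dehydrate the β-hydroxy ketone or to enolise it toward the hindered C5.

Step 10
Reactants: 16 β-hydroxy ketone; 17 isopropylmagnesium chloride
Product: 18 4β,6α-diol (4α-isopropyl; 5α-H; 9β-OTBS)
Conditions: 17 (3.5 equiv), CeCl3 (anhydrous), THF, −78 to 0 °C; aqueous work-up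
Reagents that add atoms: isopropylmagnesium chloride (17), CC(C)[Mg]Cl
Why: Organocerium 1,2-addition, chosen because the weakly basic reagent suppresses enolisation, β-hydride reduction and retro-aldol cleavage (the first equivalent only deprotonates 6-OH, which also rules out β-elimination); the nucleophile should approach C4 from the α face past H5, the β face being shielded 1,3 by the axial C1 methyl, which gives the 4β-OH, 4α-isopropyl centre.

Step 11
Reactants: 18 4β,6α-diol; 19 3-methylbutanoyl chloride
Product: 20 6α-isovalerate (4β-OH; 9β-OTBS)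
Conditions: pyridine, DMAP (cat.), CH2Cl2, 0 °C to rt
Reagents that add atoms: 3-methylbutanoyl chloride (19), CC(C)CC(=O)Cl
Why: DMAP-catalysed acylation that differentiates the secondary 6-OH from the unreactive tertiary 4-OH, so the ester is in place before any other free secondary hydroxyl exists.

Step 12
Reactants: 20 6α-isovalerate
Product: 21 9β-alcohol 6α-isovalerate (4β-OH)
Conditions: HF·pyridine, THF, 0 °C to rt
Reagents that add atoms: none
Why: Fluoride-induced cleavage of the silyl ether under slightly acidic conditions, which avoids acyl migration and ester hydrolysis.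

Step 13
Reactants: 21 9β-alcohol 6α-isovalerate
Product: 22 C9 ketone 6α-isovalerate (4β-OH)
Conditions: Dess–Martin periodinane, CH2Cl2, rt
Reagents that add atoms: none
Why: Dess–Martin oxidation returns C9 to the ketone under neutral conditions; the tertiary alcohol and the ester are inert.

Step 14
Reactants: 22 C9 ketone 6α-isovalerate
Product: 23 8-methylene-9-ketone (C8=C14; 4β-OH; 6α-isovalerate)
Conditions: (CH2O)n, i-Pr2NH·CF3CO2H, CF3CO2H (10 mol %), THF, reflux
Reagents that add atoms: paraformaldehyde (as formaldehyde), C=O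
Why: Mannich-type α-methylenation (iminium addition to the enol, then β-elimination of the amine) under weakly acidic conditions that spare ester and tertiary alcohol; C8 reacts because C10 is neopentyl next to quaternary C1.

Step 15
Reactants: 23 8-methylene-9-ketone
Product: 25 10α-triethylsilyloxy enone (C8=C14; C9 ketone; 4β-OTES; 6α-isovalerate), via bis-silylated 2-silyloxydiene 24 (not isolated)
Conditions: TESOTf, Et3N, CH2Cl2, 0 °C; crude 24, m-CPBA, NaHCO3, CH2Cl2, −20 °C
Reagents that add atoms: triethylsilyl triflate, CC[Si](CC)(CC)OS(=O)(=O)C(F)(F)F; m-chloroperbenzoic acid, OOC(=O)c1cccc(Cl)c1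
Why: Soft enolisation can only go toward C10 because C8 bears no hydrogen, and Rubottom oxidation of the resulting 2-silyloxydiene should take place at the electron-rich C9=C10 bond from the α face, anti to the methyl on the adjacent C1, so that after silyl shift the 10α-silyloxy ketone results (4-OH is silylated on the way, which is useful for steps 16 to 18).

Step 16
Reactants: 25 10α-triethylsilyloxy enone
Product: 26 9β-allylic alcohol (C8=C14; 10α-OTES; 4β-OTES; 6α-isovalerate)
Conditions: NaBH4, CeCl3·7H2O, MeOH, −78 to −20 °C
Reagents that add atoms: none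
Why: Luche 1,2-reduction of the enone; hydride is expected from the α face, away from the C1 methyl, and thus gives the undesired 9β-alcohol, which does not matter because the next two steps rebuild this centre from either epimer.

Step 17
Reactants: 26 9β-allylic alcohol
Product: 28 allylic sulfoxide (C14–S(O)Ph; C8=C9; 10α-OTES; 4β-OTES; 6α-isovalerate), via 9β-benzenesulfenate 27 (not isolated)
Conditions: PhSCl, Et3N, THF, −78 °C to rt
Reagents that add atoms: benzenesulfenyl chloride, ClSc1ccccc1
Why: O-Sulfenylation followed by spontaneous Mislow–Evans [2,3] sigmatropic rearrangement, which lies on the side of the allylic sulfoxide, flattens C9 and moves the double bond to C8=C9 (sulfur epimers are irrelevant).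

Step 18
Reactants: 28 allylic sulfoxide
Product: 30 9α-allylic alcohol (C8=C14; 10α-OTES; 4β-OTES; 6α-isovalerate), via 9α-benzenesulfenate 29 (not isolated)
Conditions: Et2NH, MeOH, 50 °C
Reagents that add atoms: none
Why: Reverse Mislow–Evans rearrangement with a thiophile: the sulfinyl oxygen is handed over suprafacially from C14 to C9 and should reach C9 on the α face, since the axial C1 methyl lies over the β face, and diethylamine cleaves the S–O bond of the small equilibrium amount of sulfenate irreversibly, giving the 9α-allylic alcohol and the C8=C14 methylene group.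

Step 19
Reactants: 30 9α-allylic alcohol
Product: 31 4β,9α,10α-triol 6α-isovalerate (C8=C14)
Conditions: HF·pyridine, THF, 0 °C to rt
Reagents that add atoms: none
Why: Fluoride-mediated removal of both triethylsilyl ethers before the acid- and base-sensitive epoxide is introduced.

Step 20
Reactants: 31 4β,9α,10α-triol 6α-isovalerate
Product: 32 target CNP0307265.1 (8α,14-epoxide; 4β,9α,10α-triol; 6α-isovalerate)
Conditions: VO(acac)2 (5 mol %), t-BuOOH, CH2Cl2, 0 °C
Reagents that add atoms: tert-butyl hydroperoxide, CC(C)(C)OO
Why: Vanadium-catalysed hydroxyl-directed epoxidation: the peroxide is bound to the metal alkoxide of the allylic 9α-OH (supported by the homoallylic 10α-OH) and oxygen is delivered to the α face of the only alkene, C8=C14, which sets C8 with the epoxide oxygen cis to 9-OH.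

Compound list
1 | 2-bromo-3-methylcyclopent-2-en-1-one | CC1=C(Br)C(=O)CC1 | starting material
2 | ethylene glycol | OCCO | starting material
3 | 6-bromo-7-methyl-1,4-dioxaspiro[4.4]non-6-ene | CC1=C(Br)C2(CC1)OCCO2 | intermediate
4 | methyl 4-chloro-4-oxobutanoate | COC(=O)CCC(=O)Cl | starting material
5 | (7-methyl-1,4-dioxaspiro[4.4]non-6-en-6-yl)lithium | CC1=C([Li])C2(CC1)OCCO2 | intermediate
6 | (7-methyl-1,4-dioxaspiro[4.4]non-6-en-6-yl)zinc chloride | CC1=C([Zn]Cl)C2(CC1)OCCO2 | intermediate
7 | methyl 4-(7-methyl-1,4-dioxaspiro[4.4]non-6-en-6-yl)-4-oxobutanoate | COC(=O)CCC(=O)C1=C(C)CCC12OCCO2 | intermediate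
8 | methyl (4S)-4-hydroxy-4-(7-methyl-1,4-dioxaspiro[4.4]non-6-en-6-yl)butanoate | COC(=O)CC[C@H](O)C1=C(C)CCC12OCCO2 | intermediate
9 | (5S)-5-(7-methyl-1,4-dioxaspiro[4.4]non-6-en-6-yl)oxolan-2-one | O=C1CC[C@H](O1)C2=C(C)CCC23OCCO3 | intermediate
10 | (2S)-2-(7-methyl-1,4-dioxaspiro[4.4]non-6-en-6-yl)-5-methylideneoxolane | C=C1CC[C@H](O1)C2=C(C)CCC23OCCO3 | intermediate
11 | (1R)-hydroazulenone, C9 ketone, C5=C6, C4 dioxolane | O=C1CCC=C2C3(OCCO3)CC[C@]2(C)C1 | intermediate
12 | 9β-alcohol of 11 | O[C@H]1CCC=C2C3(OCCO3)CC[C@]2(C)C1 | intermediate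
13 | 9β-TBS ether of 12 | CC(C)(C)[Si](C)(C)O[C@H]1CCC=C2C3(OCCO3)CC[C@]2(C)C1 | intermediate
14 | 6α-alkylborane (5α-H) | [BH2][C@H]1CC[C@H](O[Si](C)(C)C(C)(C)C)C[C@@]2(C)CCC3(OCCO3)[C@H]12 | intermediate
15 | trans-fused ketal alcohol (5α-H, 6α-OH, 9β-OTBS) | O[C@H]1CC[C@H](O[Si](C)(C)C(C)(C)C)C[C@@]2(C)CCC3(OCCO3)[C@H]12 | intermediate
16 | β-hydroxy ketone (C4 ketone, 6α-OH, 9β-OTBS) | O[C@H]1CC[C@H](O[Si](C)(C)C(C)(C)C)C[C@@]2(C)CCC(=O)[C@H]12 | intermediate
17 | isopropylmagnesium chloride | CC(C)[Mg]Cl | starting material
18 | 4β,6α-diol (4α-isopropyl, 9β-OTBS) | O[C@H]1CC[C@H](O[Si](C)(C)C(C)(C)C)C[C@@]2(C)CC[C@@](O)(C(C)C)[C@H]12 | intermediate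
19 | 3-methylbutanoyl chloride | CC(C)CC(=O)Cl | starting material
20 | 6α-isovalerate (4β-OH, 9β-OTBS) | CC(C)CC(=O)O[C@H]1CC[C@H](O[Si](C)(C)C(C)(C)C)C[C@@]2(C)CC[C@@](O)(C(C)C)[C@H]12 | intermediate
21 | 9β-alcohol 6α-isovalerate | CC(C)CC(=O)O[C@H]1CC[C@H](O)C[C@@]2(C)CC[C@@](O)(C(C)C)[C@H]12 | intermediate
22 | C9 ketone 6α-isovalerate | CC(C)CC(=O)O[C@H]1CCC(=O)C[C@@]2(C)CC[C@@](O)(C(C)C)[C@H]12 | intermediate
23 | 8-methylene-9-ketone | CC(C)CC(=O)O[C@H]1CC(=C)C(=O)C[C@@]2(C)CC[C@@](O)(C(C)C)[C@H]12 | intermediate
24 | bis-silylated 2-silyloxydiene | CC(C)CC(=O)O[C@H]1CC(=C)C(O[Si](CC)(CC)CC)=C[C@@]2(C)CC[C@@](O[Si](CC)(CC)CC)(C(C)C)[C@H]12 | intermediate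
25 | 10α-triethylsilyloxy enone | CC(C)CC(=O)O[C@H]1CC(=C)C(=O)[C@@H](O[Si](CC)(CC)CC)[C@@]2(C)CC[C@@](O[Si](CC)(CC)CC)(C(C)C)[C@H]12 | intermediate
26 | 9β-allylic alcohol | CC(C)CC(=O)O[C@H]1CC(=C)[C@H](O)[C@@H](O[Si](CC)(CC)CC)[C@@]2(C)CC[C@@](O[Si](CC)(CC)CC)(C(C)C)[C@H]12 | intermediate
27 | 9β-benzenesulfenate | CC(C)CC(=O)O[C@H]1CC(=C)[C@H](OSc3ccccc3)[C@@H](O[Si](CC)(CC)CC)[C@@]2(C)CC[C@@](O[Si](CC)(CC)CC)(C(C)C)[C@H]12 | intermediate
28 | allylic sulfoxide (C8=C9, sulfur epimers) | CC(C)CC(=O)O[C@H]1CC(CS(=O)c3ccccc3)=C[C@@H](O[Si](CC)(CC)CC)[C@@]2(C)CC[C@@](O[Si](CC)(CC)CC)(C(C)C)[C@H]12 | intermediate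
29 | 9α-benzenesulfenate | CC(C)CC(=O)O[C@H]1CC(=C)[C@@H](OSc3ccccc3)[C@@H](O[Si](CC)(CC)CC)[C@@]2(C)CC[C@@](O[Si](CC)(CC)CC)(C(C)C)[C@H]12 | intermediate
30 | 9α-allylic alcohol | CC(C)CC(=O)O[C@H]1CC(=C)[C@@H](O)[C@@H](O[Si](CC)(CC)CC)[C@@]2(C)CC[C@@](O[Si](CC)(CC)CC)(C(C)C)[C@H]12 | intermediate
31 | 4β,9α,10α-triol 6α-isovalerate (C8=C14) | CC(C)CC(=O)O[C@H]1CC(=C)[C@@H](O)[C@@H](O)[C@@]2(C)CC[C@@](O)(C(C)C)[C@H]12 | intermediate
32 | CNP0307265.1 | CC(C)CC(=O)O[C@H]1C[C@]2(CO2)[C@@H](O)[C@@H](O)[C@@]2(C)CC[C@@](O)(C(C)C)[C@H]12 | target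

Total step count: 20. Longest linear sequence: 20 steps (1 to 32).

Steps most likely to fail

Step 5. In the boat array C7 and the C1 methyl both point into the fold, so the barrier may be high. Proton-catalysed drift of the exocyclic double bond into the ether ring could then win, or heterolysis of the allylic C6–O bond with erosion of the chirality transfer. The fallback leaves the neutral thermal mode for an aluminium-promoted reductive rearrangement. Compound 10 is treated with i-Bu3Al in CH2Cl2 from −78 °C to rt. Binding of aluminium to the ring oxygen weakens C6–O, so the shift should run below room temperature. The aluminium-bound ketone 11 is reduced in the flask by hydride transfer from an isobutyl group. The fallback sets out from 10 and comes back at alcohol 12, so step 6 is skipped. No compound outside the list is made (entry F0). The group to watch is the dioxolane, which competes for the Lewis acid.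

Step 8. The alkene lies between two fully substituted carbons, and the rest of the seven-membered ring folds under the α face. The addition may therefore be slow, and facial selectivity against the methyl-bearing β face may be poor. The fallback replaces kinetic face selection by thermodynamic control and sets out from 13. Hydroboration–oxidation is run without regard to face and gives 15 together with the cis-fused 5β-H,6β-alcohol F1. Dess–Martin oxidation of the mixture gives the cis-fused C6 ketone F2 and the trans-fused C6 ketone F3. NaOMe in MeOH equilibrates C5, now α to the carbonyl, toward the expected more stable trans-fused F3. Single-electron reduction with SmI2/H2O/Et3N in THF should then give the more stable equatorial 6α-alcohol, and the route is rejoined at 15.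

Step 10. The hindered ketone may be reduced by hydride transfer from the isopropyl reagent. It may also enolise toward C5, with loss of the trans fusion or of the C6 oxygen, and the free alkoxide may trigger retro-aldol opening. The fallback changes both the substrate and the nucleophile and sets out from 16. TESCl/imidazole gives the 6α-triethylsilyl ether ketone F4. 2-Propenylmagnesium bromide with CeCl3 is slimmer and has no transferable β-hydrogen, and it gives the 4α-isopropenyl carbinol F5. Hydrogenation (H2, Pd/C, EtOAc) gives the 4α-isopropyl carbinol F6. Selective cleavage of the triethylsilyl ether (PPTS, MeOH, 0 °C) returns to diol 18.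

Further compounds
F0 | step 5 | none | none
F1 | step 8 | cis-fused 5β-H,6β-alcohol (9β-OTBS, C4 dioxolane) | O[C@@H]1CC[C@H](O[Si](C)(C)C(C)(C)C)C[C@@]2(C)CCC3(OCCO3)[C@@H]12
F2 | step 8 | cis-fused C6 ketone (5β-H) | O=C1CC[C@H](O[Si](C)(C)C(C)(C)C)C[C@@]2(C)CCC3(OCCO3)[C@@H]12
F3 | step 8 | trans-fused C6 ketone (5α-H) | O=C1CC[C@H](O[Si](C)(C)C(C)(C)C)C[C@@]2(C)CCC3(OCCO3)[C@H]12
F4 | step 10 | 6α-triethylsilyl ether ketone | CC[Si](CC)(CC)O[C@H]1CC[C@H](O[Si](C)(C)C(C)(C)C)C[C@@]2(C)CCC(=O)[C@H]12
F5 | step 10 | 4α-isopropenyl carbinol | CC[Si](CC)(CC)O[C@H]1CC[C@H](O[Si](C)(C)C(C)(C)C)C[C@@]2(C)CC[C@@](O)(C(C)=C)[C@H]12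
F6 | step 10 | 4α-isopropyl carbinol (6α-OTES) | CC[Si](CC)(CC)O[C@H]1CC[C@H](O[Si](C)(C)C(C)(C)C)C[C@@]2(C)CC[C@@](O)(C(C)C)[C@H]12
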